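The oxolane ring (O1, C2–C5) is pseudo-meso: C3 and C4 carry cis methyls, each aryl is trans to its neighbouring methyl, and only the side chain on the C5 aryl breaks the mirror plane. Both C–aryl bonds are therefore cut back to meso-2,3-dimethylsuccinic anhydride, whose carbonyls are told apart by a Rh-catalysed enantioselective arylation. The ring is closed last: 1,4-diol 17, formed in the flask from hydroxy ketone 16, is cyclodehydrated in acid. Because C2 and C5 are both p-oxybenzylic, their C–O bonds ionise reversibly (quinone-methide cations), so one operation closes the ring, sets C2 and C5 under thermodynamic control and frees the three phenols.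

Key step: step 9

Assumption 1: in the two catalytic enantioselective steps (2 and 6) the ligand antipode named is the one expected to give the stated product; the sense of induction is checked on the first run and the other antipode is used if it is opposite.
Assumption 2: 13, 14 and 16 are drawn as the major (Felkin) carbinol epimer; the minor epimer is carried along, because this centre is reset in step 9.

Step 1
Reactants: 1 1-methoxy-4-(prop-1-yn-1-yl)benzene; 2 (5-bromo-2-methoxyphenyl)boronic acid
Product: 3 4-bromo-1-methoxy-2-[(E)-1-(4-methoxyphenyl)prop-1-en-2-yl]benzene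
Conditions: [Rh(cod)OH]2 (cat.), dioxane/H2O 10:1, 90 °C, 2 in excess
Reagents that add atoms: none
Why: Rh-catalysed syn-hydroarylation of an internal aryl alkyl alkyne with an arylboronic acid should place the aryl group on the methyl-bearing carbon (rhodium at the carbon next to the anisyl ring) and, after protonolysis, give the E alkene, while Rh(I) leaves the C–Br bond alone.

Step 2
Reactants: 3 4-bromo-1-methoxy-2-[(E)-1-(4-methoxyphenyl)prop-1-en-2-yl]benzene
Product: 4 4-bromo-1-methoxy-2-[(2R)-1-(4-methoxyphenyl)propan-2-yl]benzene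
Conditions: H2 (50 bar), [Ir(cod)((S)-t-Bu-PHOX)]BArF (cat.), CH2Cl2, rt
Reagents that add atoms: none
Why: Ir–N,P-catalysed asymmetric hydrogenation of an unfunctionalised E-trisubstituted aryl alkene (the α-methylstilbene class) should set the benzylic centre as R by catalyst control of the alkene face, with aryl bromide and ethers inert.

Step 3
Reactants: 4 4-bromo-1-methoxy-2-[(2R)-1-(4-methoxyphenyl)propan-2-yl]benzene
Product: 5 4-bromo-2-[(2R)-1-(4-hydroxyphenyl)propan-2-yl]phenol
Conditions: BBr3 (3 equiv), CH2Cl2, −78 → 0 °C; H2O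
Reagents that add atoms: none
Why: Lewis-acid cleavage of both aryl methyl ethers should be clean here because the molecule holds no other acid-sensitive group and the stereocentre carries no leaving group.

Step 4
Reactants: 5 4-bromo-2-[(2R)-1-(4-hydroxyphenyl)propan-2-yl]phenol
Product: 6 4-bromo-1-(methoxymethoxy)-2-[(2R)-1-[4-(methoxymethoxy)phenyl]propan-2-yl]benzene
Conditions: MOMCl (3 equiv), i-Pr2NEt, CH2Cl2, 0 °C → rt
Reagents that add atoms: chloromethyl methyl ether, COCCl
Why: O-alkylation of both phenols gives methoxymethyl acetals that tolerate organolithium, zinc and borohydride reagents and fall off under the acid of the last step.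

Step 5
Reactants: 7 meso-(2R,3S)-2,3-dimethylbutanedioic acid
Product: 8 cis-(3R,4S)-3,4-dimethyloxolane-2,5-dione
Conditions: AcCl, reflux; evaporate
Reagents that add atoms: none
Why: cyclodehydration of the 1,4-diacid through its mixed anhydride should give the five-membered anhydride without epimerising the methine centres, so the cis (meso) relationship is kept.

Step 6
Reactants: 8 cis-(3R,4S)-3,4-dimethyloxolane-2,5-dione; 9 1-bromo-4-(methoxymethoxy)benzene
Product: 12 (2R,3S)-4-[4-(methoxymethoxy)phenyl]-2,3-dimethyl-4-oxobutanoic acid, via aryllithium 10 (not isolated), via arylzinc triflate 11 (not isolated)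
Conditions: 9, n-BuLi, THF, −78 °C; Zn(OTf)2, → rt; then 8, [Rh(cod)Cl]2 (4 mol%), (S)-t-Bu-PHOX (8 mol%), 50 °C; 1 M HCl
Reagents that add atoms: none
Why: Rh-catalysed enantioselective desymmetrising acylation of a meso cyclic anhydride with an arylzinc (enantiotopic C–O oxidative addition, transmetallation, reductive elimination) should arylate only the carbonyl next to the S-configured methine, and because neither methine is touched the anti dimethyl unit is carried over as (2R,3S).

Step 7
Reactants: 12 (2R,3S)-4-[4-(methoxymethoxy)phenyl]-2,3-dimethyl-4-oxobutanoic acid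
Product: 14 (3R,4S,5S)-5-[4-(methoxymethoxy)phenyl]-3,4-dimethyloxolan-2-one, via hydroxy acid 13 (not isolated)
Conditions: NaBH4, EtOH/aq. NaHCO3, 0 °C; aq. citric acid; then PPTS (cat.), toluene, 50 °C
Reagents that add atoms: none
Why: Felkin–Anh reduction of the aryl ketone should give mainly the carbinol with OH anti to the neighbouring methyl (4S), and the γ-hydroxy acid then lactonises under mild acid that leaves the MOM group in place.

Step 8
Reactants: 14 (3R,4S,5S)-5-[4-(methoxymethoxy)phenyl]-3,4-dimethyloxolan-2-one; 6 4-bromo-1-(methoxymethoxy)-2-[(2R)-1-[4-(methoxymethoxy)phenyl]propan-2-yl]benzene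
Product: 16 (2R,3S,4S)-4-hydroxy-1-{4-(methoxymethoxy)-3-[(2R)-1-[4-(methoxymethoxy)phenyl]propan-2-yl]phenyl}-4-[4-(methoxymethoxy)phenyl]-2,3-dimethylbutan-1-one, via aryllithium 15 (not isolated)
Conditions: 6 (1.3 equiv), n-BuLi, THF, −78 °C; then 14, −78 °C; aq. NH4Cl
Reagents that add atoms: none
Why: bromine–lithium exchange followed by single addition of the aryllithium to the γ-lactone should stop at the lithium hemiketal alkoxide at −78 °C, which opens on work-up to the hydroxy ketone (in equilibrium with its cyclic hemiketal) without forming or touching a stereocentre.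

Step 9
Reactants: 16 (2R,3S,4S)-4-hydroxy-1-{4-(methoxymethoxy)-3-[(2R)-1-[4-(methoxymethoxy)phenyl]propan-2-yl]phenyl}-4-[4-(methoxymethoxy)phenyl]-2,3-dimethylbutan-1-one
Product: 18 4-[(2S,3S,4R,5R)-5-{4-hydroxy-3-[(2R)-1-(4-hydroxyphenyl)propan-2-yl]phenyl}-3,4-dimethyloxolan-2-yl]phenol, via diol 17 (not isolated)
Conditions: NaBH4, MeOH, 0 °C; then conc. HCl to 2 M, 45 °C, dilute (0.02 M), until the isomer ratio is constant
Reagents that add atoms: none
Why: Borohydride reduces the ketone of 16 to the 1,4-diol 17 (both C1 epimers), and the acid then cleaves the three MOM acetals to dimethoxymethane and ionises either p-oxybenzylic carbinol to a cation that is a protonated p-quinone methide, which the other hydroxyl captures. The closest known reaction type is the acid-mediated cyclodehydration of 1,4-diaryl-2,3-dimethylbutane-1,4-diols to 2,5-diaryl-3,4-dimethyltetrahydrofurans. The oxolane closes in the 5-exo-trig mode, the hydroxyl oxygen adding to the exocyclic methine carbon of the quinone methide (C2 or C5) to form the C–O bond. C2 and C5 are set under thermodynamic control, because each benzylic C–O bond re-ionises until each aryl sits trans to the methyl on the neighbouring carbon, with the untouched centres C3 (S) and C4 (R) as the controlling elements, so the carbinol configurations of 17 do not matter. The step needs ether formation to win over E1 loss of the C3/C4 hydrogens and over Friedel–Crafts attack, and it needs the trans,cis,trans isomer; the first is secured by fast five-membered capture with methanol as a reversible external trap and by the ring positions ortho to the benzylic carbons being meta to oxygen and thus not nucleophilic, the second by the steric bias of the cis-dimethyl unit.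

Compound list
1 | 1-methoxy-4-(prop-1-yn-1-yl)benzene | CC#Cc1ccc(OC)cc1 | starting material
2 | (5-bromo-2-methoxyphenyl)boronic acid | COc1ccc(Br)cc1B(O)O | starting material
3 | 4-bromo-1-methoxy-2-[(E)-1-(4-methoxyphenyl)prop-1-en-2-yl]benzene | COc1ccc(Br)cc1/C(C)=C/c1ccc(OC)cc1 | intermediate
4 | 4-bromo-1-methoxy-2-[(2R)-1-(4-methoxyphenyl)propan-2-yl]benzene | COc1ccc(Br)cc1[C@H](C)Cc1ccc(OC)cc1 | intermediate
5 | 4-bromo-2-[(2R)-1-(4-hydroxyphenyl)propan-2-yl]phenol | Oc1ccc(Br)cc1[C@H](C)Cc1ccc(O)cc1 | intermediate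
6 | 4-bromo-1-(methoxymethoxy)-2-[(2R)-1-[4-(methoxymethoxy)phenyl]propan-2-yl]benzene | COCOc1ccc(Br)cc1[C@H](C)Cc1ccc(OCOC)cc1 | intermediate
7 | meso-(2R,3S)-2,3-dimethylbutanedioic acid | C[C@@H](C(=O)O)[C@H](C)C(=O)O | starting material
8 | cis-(3R,4S)-3,4-dimethyloxolane-2,5-dione (meso anhydride) | C[C@@H]1[C@H](C)C(=O)OC1=O | intermediate
9 | 1-bromo-4-(methoxymethoxy)benzene | COCOc1ccc(Br)cc1 | starting material
10 | [4-(methoxymethoxy)phenyl]lithium | [Li]c1ccc(OCOC)cc1 | intermediate
11 | [4-(methoxymethoxy)phenyl]zinc trifluoromethanesulfonate | COCOc1ccc(cc1)[Zn]OS(=O)(=O)C(F)(F)F | intermediate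
12 | (2R,3S)-4-[4-(methoxymethoxy)phenyl]-2,3-dimethyl-4-oxobutanoic acid | C[C@@H](C(=O)O)[C@H](C)C(=O)c1ccc(OCOC)cc1 | intermediate
13 | (2R,3S,4S)-4-hydroxy-4-[4-(methoxymethoxy)phenyl]-2,3-dimethylbutanoic acid | C[C@@H](C(=O)O)[C@H](C)[C@@H](c1ccc(OCOC)cc1)O | intermediate
14 | (3R,4S,5S)-5-[4-(methoxymethoxy)phenyl]-3,4-dimethyloxolan-2-one (methyls cis, aryl trans to the C4 methyl) | C[C@@H]1[C@H](C)[C@@H](c2ccc(OCOC)cc2)OC1=O | intermediate
15 | {4-(methoxymethoxy)-3-[(2R)-1-[4-(methoxymethoxy)phenyl]propan-2-yl]phenyl}lithium | [Li]c1ccc(OCOC)c(c1)[C@H](C)Cc1ccc(OCOC)cc1 | intermediate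
16 | (2R,3S,4S)-4-hydroxy-1-{4-(methoxymethoxy)-3-[(2R)-1-[4-(methoxymethoxy)phenyl]propan-2-yl]phenyl}-4-[4-(methoxymethoxy)phenyl]-2,3-dimethylbutan-1-one | C[C@@H](C(=O)c1ccc(OCOC)c(c1)[C@H](C)Cc1ccc(OCOC)cc1)[C@H](C)[C@@H](c1ccc(OCOC)cc1)O | intermediate
17 | (2R,3S,4S)-1-{4-(methoxymethoxy)-3-[(2R)-1-[4-(methoxymethoxy)phenyl]propan-2-yl]phenyl}-4-[4-(methoxymethoxy)phenyl]-2,3-dimethylbutane-1,4-diol, both C1 epimers (C1 left undefined) | C[C@@H](C(O)c1ccc(OCOC)c(c1)[C@H](C)Cc1ccc(OCOC)cc1)[C@H](C)[C@@H](c1ccc(OCOC)cc1)O | intermediate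
18 | 4-[(2S,3S,4R,5R)-5-{4-hydroxy-3-[(2R)-1-(4-hydroxyphenyl)propan-2-yl]phenyl}-3,4-dimethyloxolan-2-yl]phenol | C[C@@H]1[C@H](C)[C@@H](c2ccc(O)cc2)O[C@H]1c1ccc(O)c([C@H](C)Cc2ccc(O)cc2)c1 | target

Total step count: 9. Longest linear sequence: 6 steps (1, 2, 3, 4, 8, 9).

Steps most likely to fail

Step 9. The one-pot acid stage may stall before full equilibration, or lose material through E1 elimination, oligomerisation or alkylation of the freed phenols by the released methoxymethyl cation. The fallback sets out from 16 and returns at 18; it separates ring closure from deprotection and avoids Brønsted acid. The cyclic hemiketal form of 16 is reduced with Et3SiH/BF3·OEt2 (CH2Cl2, −78 → 0 °C). Hydride adds to the cyclic oxocarbenium ion, and brief warming with BF3 lets the benzylic centres settle trans to their neighbouring methyls. This should give (2S,3S,4R,5R)-2-[4-(methoxymethoxy)phenyl]-5-{4-(methoxymethoxy)-3-[(2R)-1-[4-(methoxymethoxy)phenyl]propan-2-yl]phenyl}-3,4-dimethyloxolane F1. The MOM groups are then removed with ZnBr2/n-PrSH (CH2Cl2, 0 °C), the thiol trapping the methoxymethyl unit, to give 18.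

Step 6. Discrimination between the enantiotopic carbonyls may be insufficient, transmetallation from the arylzinc may be slow, or the methine next to the new ketone may epimerise. The fallback sets out from 8 and returns at 14. Cinchona-alkaloid-mediated methanolysis of 8 (quinine-type catalyst, MeOH, toluene, low temperature) gives (2S,3R)-4-methoxy-2,3-dimethyl-4-oxobutanoic acid F2. EtSH/DCC/DMAP converts it into methyl (2R,3S)-4-(ethylsulfanyl)-2,3-dimethyl-4-oxobutanoate F3. Liebeskind–Srogl coupling with [4-(methoxymethoxy)phenyl]boronic acid (Pd2(dba)3, tri(2-furyl)phosphine, CuTC, THF, 50 °C) gives methyl (2R,3S)-4-[4-(methoxymethoxy)phenyl]-2,3-dimethyl-4-oxobutanoate F4. NaBH4 reduction and PPTS-catalysed lactonisation with loss of methanol then give 14.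

Step 2. The ortho-methoxy group twists the aryl ring and may bind iridium, so facial selectivity or turnover may be poor. The fallback sets out from 2 and returns at 4. Rh/BINAP-catalysed conjugate addition of 2 to tert-butyl (E)-but-2-enoate (Hayashi–Miyaura reaction) gives tert-butyl (3R)-3-(5-bromo-2-methoxyphenyl)butanoate F5. TFA frees (3R)-3-(5-bromo-2-methoxyphenyl)butanoic acid F6. N-Hydroxyphthalimide/DIC gives 1,3-dioxoisoindolin-2-yl (3R)-3-(5-bromo-2-methoxyphenyl)butanoate F7. Iron-catalysed decarboxylative coupling of this redox-active ester with (4-methoxyphenyl)zinc chloride then gives 4; the stereocentre is β to the radical site and is not touched.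

Further compounds
F1 | step 9 | (2S,3S,4R,5R)-2-[4-(methoxymethoxy)phenyl]-5-{4-(methoxymethoxy)-3-[(2R)-1-[4-(methoxymethoxy)phenyl]propan-2-yl]phenyl}-3,4-dimethyloxolane | C[C@@H]1[C@H](C)[C@@H](c2ccc(OCOC)cc2)O[C@H]1c1ccc(OCOC)c([C@H](C)Cc2ccc(OCOC)cc2)c1
F2 | step 6 | (2S,3R)-4-methoxy-2,3-dimethyl-4-oxobutanoic acid | C[C@@H](C(=O)OC)[C@H](C)C(=O)O
F3 | step 6 | methyl (2R,3S)-4-(ethylsulfanyl)-2,3-dimethyl-4-oxobutanoate | C[C@@H](C(=O)OC)[C@H](C)C(=O)SCC
F4 | step 6 | methyl (2R,3S)-4-[4-(methoxymethoxy)phenyl]-2,3-dimethyl-4-oxobutanoate | C[C@@H](C(=O)OC)[C@H](C)C(=O)c1ccc(OCOC)cc1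
F5 | step 2 | tert-butyl (3R)-3-(5-bromo-2-methoxyphenyl)butanoate | COc1ccc(Br)cc1[C@H](C)CC(=O)OC(C)(C)C
F6 | step 2 | (3R)-3-(5-bromo-2-methoxyphenyl)butanoic acid | COc1ccc(Br)cc1[C@H](C)CC(=O)O
F7 | step 2 | 1,3-dioxoisoindolin-2-yl (3R)-3-(5-bromo-2-methoxyphenyl)butanoate | COc1ccc(Br)cc1[C@H](C)CC(=O)ON1C(=O)c2ccccc2C1=O
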